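Plan
1. Retrosynthetic cuts: the lactone Cα–CH2 bond (enolate benzylation) separates a dihydrobenzofuran benzylic bromide from a β-benzyl lactone. The lactone is then cut at Cβ–CH2 (auxiliary-directed succinate benzylation) and at C7'–C8' of the keto arm (aldol), and the bromide at C2–C3 of the dihydrobenzofuran. Both halves are cut at the aryl–CH2CO2 bond (malonate arylation of one 5-bromovanillin ether), so a single arylacetic acid feeds both.
2. Enabling feature: C2 of the 2,3-dihydrobenzofuran is an O1-bound benzylic CH carrying the guaiacyl ring, and C3 is the α-carbon of an arylacetic ester carrying the one-carbon oxygenated group. A carbenoid at C3 can therefore insert into a C–H bond of the ArO–CH2–Ar' ether, making C2–C3 and the five-membered ring at once.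
3. Forward order: 5-bromovanillin gives the common acid (steps 1–5). Branch A: diazo ester, dihydrofuran ring closed in step 8, trans alcohol, bromide. Branch B: aldol arm masked as an acetonide, bromide, lactone ring closed in step 22. The halves are joined at lactone Cα (step 23), followed by acetal/trityl removal, benzylic oxidation to the ketone and hydrogenolysis.
4. Stereochemistry: C2 from the chiral dirhodium carboxylate (step 8); C3 by equilibration to trans (step 9); C8' from an Evans syn-aldol (step 15); lactone Cβ from an Evans alkylation (step 21); lactone Cα by alkylation anti to the β-substituent (step 23).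

Key step: step 8

Assumption: the catalyst antipode that gives the 2S series is written as Rh2(R-PTTL)4 (dirhodium tetrakis[N-phthaloyl-(R)-tert-leucinate]); if a trial run shows the opposite sense of induction, Rh2(S-PTTL)4 is used and nothing else changes.

Abbreviations and locants: BMB = 4-(benzyloxy)-3-methoxybenzyl; TIPS = triisopropylsilyl; Tr = triphenylmethyl; ArD = 3-[(4R,5S)-4-(4-benzyloxy-3-methoxyphenyl)-2,2-dimethyl-1,3-dioxan-5-yl]-5-methoxy-4-(BMB-oxy)phenyl. Dihydrobenzofuran atoms are O1, C2, C3; the keto arm is C7' (carbinol, later carbonyl), C8' (its α-carbon), C9' (CH2OH); the lactone carbons are Cα and Cβ; ring B is the arene that carries the keto arm. The BMB group plays two parts: in branch A its CH2 becomes C2, in branch B it protects the ring B phenol until the last step.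

Step 1
Reactants: 1 5-bromovanillin (3-bromo-4-hydroxy-5-methoxybenzaldehyde); 2 4-(benzyloxy)-3-methoxybenzyl alcohol
Product: 3 3-bromo-5-methoxy-4-(BMB-oxy)benzaldehyde
Conditions: PPh3, DIAD, THF, 0 °C to rt
Reagents that add atoms: none
Why: Mitsunobu etherification, in which the acidic phenol of 1 displaces the phosphonium-activated primary benzylic alcohol under neutral conditions that leave the aldehyde and the aryl bromide untouched.

Step 2
Reactants: 3 3-bromo-5-methoxy-4-(BMB-oxy)benzaldehyde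
Product: 4 [3-bromo-5-methoxy-4-(BMB-oxy)phenyl]methanol
Conditions: NaBH4, MeOH/THF, 0 °C
Reagents that add atoms: none
Why: Borohydride reduction of the aryl aldehyde to the benzylic alcohol, to which the aryl bromide and the benzyl-type ethers are inert.

Step 3
Reactants: 4 [3-bromo-5-methoxy-4-(BMB-oxy)phenyl]methanol
Product: 5 [3-bromo-5-methoxy-4-(BMB-oxy)benzyl]oxy-triisopropylsilane
Conditions: TIPSCl, imidazole, DMF, rt
Reagents that add atoms: triisopropylsilyl chloride, CC(C)[Si](Cl)(C(C)C)C(C)C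
Why: Silylation of the primary alcohol gives a base- and heat-stable ether that masks the future benzylic bromide through the palladium, carbenoid, hydride and boron enolate steps.

Step 4
Reactants: 5 [3-bromo-5-methoxy-4-(BMB-oxy)benzyl]oxy-triisopropylsilane; 6 dimethyl malonate
Product: 7 dimethyl 2-[3-methoxy-2-(BMB-oxy)-5-(TIPSO-methyl)phenyl]malonate
Conditions: Pd(OAc)2 (3 mol%), P(t-Bu)3·HBF4 (6 mol%), K3PO4, toluene, 80 °C
Reagents that add atoms: none
Why: Palladium-catalysed α-arylation of a malonate enolate, where the bulky electron-rich phosphine allows oxidative addition of the ortho-alkoxy aryl bromide and C–C reductive elimination, and phosphate is too weak a base to harm the ethers.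

Step 5
Reactants: 7 dimethyl 2-[3-methoxy-2-(BMB-oxy)-5-(TIPSO-methyl)phenyl]malonate
Product: 9 2-[3-methoxy-2-(BMB-oxy)-5-(TIPSO-methyl)phenyl]acetic acid, via arylmalonic acid 8 (not isolated)
Conditions: LiOH, THF/MeOH/H2O, 60 °C; 1 M HCl to pH 3, 0 °C; pyridine, 80 °C
Reagents that add atoms: lithium hydroxide, [Li+].[OH-]
Why: Ester saponification followed by decarboxylation of the arylmalonic acid, which loses CO2 easily because the carbanion is benzylic, under conditions (hydroxide, brief pH 3, warm pyridine) that the TIPS and benzyl-type ethers tolerate.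

Step 6
Reactants: 9 2-[3-methoxy-2-(BMB-oxy)-5-(TIPSO-methyl)phenyl]acetic acid
Product: 10 methyl 2-[3-methoxy-2-(BMB-oxy)-5-(TIPSO-methyl)phenyl]acetate
Conditions: MeI, K2CO3, DMF, rt
Reagents that add atoms: iodomethane, CI
Why: SN2 O-methylation of the carboxylate gives the methyl ester needed for diazo transfer without acid that could remove the silyl group.

Step 7
Reactants: 10 methyl 2-[3-methoxy-2-(BMB-oxy)-5-(TIPSO-methyl)phenyl]acetate
Product: 11 methyl 2-diazo-2-[3-methoxy-2-(BMB-oxy)-5-(TIPSO-methyl)phenyl]acetate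
Conditions: p-ABSA, DBU, MeCN, 0 °C to rt
Reagents that add atoms: 4-acetamidobenzenesulfonyl azide (p-ABSA), CC(=O)Nc1ccc(cc1)S(=O)(=O)N=[N+]=[N-]
Why: Regitz diazo transfer, in which the DBU-generated arylacetate enolate attacks the terminal nitrogen of the sulfonyl azide and the adduct collapses to the aryl diazoacetate and the sulfonamide.

Step 8
Reactants: 11 methyl 2-diazo-2-[3-methoxy-2-(BMB-oxy)-5-(TIPSO-methyl)phenyl]acetate
Product: 12 methyl (2S,3R)-2-(4-benzyloxy-3-methoxyphenyl)-7-methoxy-5-(TIPSO-methyl)-2,3-dihydrobenzofuran-3-carboxylate (cis)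
Conditions: Rh2(R-PTTL)4 (1 mol%), toluene, −60 °C, high dilution
Reagents that add atoms: none
Why: The diazo ester loses N2 on the dirhodium core to give a donor–acceptor rhodium carbenoid, which inserts through a concerted, asynchronous three-centre transition state with hydride-shift character into one C–H bond of the O–CH2–aryl group five atoms away. The closest known reaction type is the chiral dirhodium tetracarboxylate-catalysed 1,5 C–H insertion of methyl 2-(2-benzyloxyphenyl)diazoacetates, which gives cis-2-aryl-2,3-dihydrobenzofuran-3-carboxylates. The dihydrofuran ring closes by this 1,5-insertion, the carbenoid carbon (C3) bonding to the former benzylic CH2 (C2), which is the only five-membered-ring mode open to the carbenoid. C2 should be set by the chiral carboxylate ligands, which differentiate the two enantiotopic benzylic hydrogens, while C3 should arise cis because ester and aryl lie on the same face in the compact insertion transition state; C3 is corrected in step 9. The step needs site selectivity for this C–H bond over cycloaddition to the electron-rich benzyl ring, carbene dimerisation and the OCH3 groups; the target C–H bond is activated by both the ether oxygen and the 4-alkoxyaryl ring and is the only activated one within reach (insertion into the neighbouring OCH3 would require a meta-bridged ring), and low temperature and dilution suppress the bimolecular paths.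

Step 9
Reactants: 12 methyl (2S,3R)-2-(4-benzyloxy-3-methoxyphenyl)-7-methoxy-5-(TIPSO-methyl)-2,3-dihydrobenzofuran-3-carboxylate (cis)
Product: 13 methyl (2S,3S)-2-(4-benzyloxy-3-methoxyphenyl)-7-methoxy-5-(TIPSO-methyl)-2,3-dihydrobenzofuran-3-carboxylate (trans)
Conditions: NaOMe (0.3 equiv), MeOH/THF, 0 °C to rt
Reagents that add atoms: none
Why: Thermodynamic epimerisation through the ester enolate at C3 relieves the cis aryl/ester interaction and should give the trans ester, while C2 has no acidic hydrogen and keeps its configuration.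

Step 10
Reactants: 13 methyl (2S,3S)-2-(4-benzyloxy-3-methoxyphenyl)-7-methoxy-5-(TIPSO-methyl)-2,3-dihydrobenzofuran-3-carboxylate (trans)
Product: 14 [(2S,3R)-2-(4-benzyloxy-3-methoxyphenyl)-7-methoxy-5-(TIPSO-methyl)-2,3-dihydrobenzofuran-3-yl]methanol (trans)
Conditions: LiAlH4, THF, 0 °C
Reagents that add atoms: none
Why: Hydride reduction of the ester to the primary alcohol with no change in spatial arrangement at C2 or C3 (the C3 descriptor changes only because the substituent priorities change).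

Step 11
Reactants: 14 [(2S,3R)-2-(4-benzyloxy-3-methoxyphenyl)-7-methoxy-5-(TIPSO-methyl)-2,3-dihydrobenzofuran-3-yl]methanol (trans)
Product: 15 (2S,3R)-2-(4-benzyloxy-3-methoxyphenyl)-7-methoxy-5-(TIPSO-methyl)-3-(TrO-methyl)-2,3-dihydrobenzofuran
Conditions: TrCl, Et3N, DMAP (cat.), CH2Cl2, rt
Reagents that add atoms: trityl chloride, ClC(c1ccccc1)(c1ccccc1)c1ccccc1
Why: Tritylation of the primary alcohol gives an ether that is stable to fluoride, Appel conditions and a lactone enolate and can later be cleaved together with the acetonide by weak aqueous acid.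

Step 12
Reactants: 15 (2S,3R)-2-(4-benzyloxy-3-methoxyphenyl)-7-methoxy-5-(TIPSO-methyl)-3-(TrO-methyl)-2,3-dihydrobenzofuran
Product: 16 [(2S,3R)-2-(4-benzyloxy-3-methoxyphenyl)-7-methoxy-3-(TrO-methyl)-2,3-dihydrobenzofuran-5-yl]methanol
Conditions: Bu4NF, THF, 0 °C to rt
Reagents that add atoms: none
Why: Fluoride-mediated desilylation frees the benzylic alcohol, and trityl and benzyl ethers are inert to fluoride.

Step 13
Reactants: 16 [(2S,3R)-2-(4-benzyloxy-3-methoxyphenyl)-7-methoxy-3-(TrO-methyl)-2,3-dihydrobenzofuran-5-yl]methanol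
Product: 17 (2S,3R)-5-(bromomethyl)-2-(4-benzyloxy-3-methoxyphenyl)-7-methoxy-3-(TrO-methyl)-2,3-dihydrobenzofuran
Conditions: CBr4, PPh3, CH2Cl2, 0 °C; used at once
Reagents that add atoms: carbon tetrabromide, BrC(Br)(Br)Br
Why: Appel bromination converts the electron-rich benzylic alcohol into the bromide under neutral conditions, avoiding the acid that would endanger the trityl ether.

Step 14
Reactants: 9 2-[3-methoxy-2-(BMB-oxy)-5-(TIPSO-methyl)phenyl]acetic acid; 18 (R)-4-benzyl-1,3-oxazolidin-2-one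
Product: 20 (R)-4-benzyl-3-{2-[3-methoxy-2-(BMB-oxy)-5-(TIPSO-methyl)phenyl]acetyl}-1,3-oxazolidin-2-one, via mixed pivalic anhydride 19 (not isolated)
Conditions: PivCl, Et3N, THF, −20 °C; then 18, LiCl, rt
Reagents that add atoms: none
Why: N-Acylation of the oxazolidinone by a mixed anhydride, the lithium-activated auxiliary attacking the less hindered arylacetyl carbonyl.

Step 15
Reactants: 20 (R)-4-benzyl-3-{2-[3-methoxy-2-(BMB-oxy)-5-(TIPSO-methyl)phenyl]acetyl}-1,3-oxazolidin-2-one; 21 4-(benzyloxy)-3-methoxybenzaldehyde (O-benzylvanillin)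
Product: 22 (R)-4-benzyl-3-{(2R,3R)-3-(4-benzyloxy-3-methoxyphenyl)-3-hydroxy-2-[3-methoxy-2-(BMB-oxy)-5-(TIPSO-methyl)phenyl]propanoyl}-1,3-oxazolidin-2-one (syn aldol)
Conditions: Bu2BOTf, i-Pr2NEt, CH2Cl2, −78 to 0 °C; 21, −78 to 0 °C; pH 7 buffer, MeOH, 30% H2O2, 0 °C
Reagents that add atoms: none
Why: Evans syn-aldol reaction, in which the Z-boron enolate reacts through a closed chair transition state on the face away from the auxiliary benzyl group, setting C8' (2R in the imide, S in the target numbering) and the transient C7' carbinol syn to it.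

Step 16
Reactants: 22 (R)-4-benzyl-3-{(2R,3R)-3-(4-benzyloxy-3-methoxyphenyl)-3-hydroxy-2-[3-methoxy-2-(BMB-oxy)-5-(TIPSO-methyl)phenyl]propanoyl}-1,3-oxazolidin-2-one (syn aldol)
Product: 23 (1R,2S)-1-(4-benzyloxy-3-methoxyphenyl)-2-[3-methoxy-2-(BMB-oxy)-5-(TIPSO-methyl)phenyl]propane-1,3-diol
Conditions: LiBH4, MeOH (1 equiv), THF, 0 °C
Reagents that add atoms: none
Why: Reductive cleavage of the imide by borohydride gives the 1,3-diol and returns the auxiliary under non-enolising conditions that should leave C8' intact.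

Step 17
Reactants: 23 (1R,2S)-1-(4-benzyloxy-3-methoxyphenyl)-2-[3-methoxy-2-(BMB-oxy)-5-(TIPSO-methyl)phenyl]propane-1,3-diol
Product: 24 (4R,5S)-4-(4-benzyloxy-3-methoxyphenyl)-5-[3-methoxy-2-(BMB-oxy)-5-(TIPSO-methyl)phenyl]-2,2-dimethyl-1,3-dioxane
Conditions: Me2C(OMe)2, PPTS (cat.), CH2Cl2, rt
Reagents that add atoms: 2,2-dimethoxypropane, COC(C)(C)OC
Why: Acid-catalysed transketalisation ties the 1,3-diol up as an isopropylidene acetal that is stable to fluoride, strong bases and hydride.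

Step 18
Reactants: 24 (4R,5S)-4-(4-benzyloxy-3-methoxyphenyl)-5-[3-methoxy-2-(BMB-oxy)-5-(TIPSO-methyl)phenyl]-2,2-dimethyl-1,3-dioxane
Product: 25 ArD-methanol, {3-[(4R,5S)-4-(4-benzyloxy-3-methoxyphenyl)-2,2-dimethyl-1,3-dioxan-5-yl]-5-methoxy-4-(BMB-oxy)phenyl}methanol
Conditions: Bu4NF, THF, 0 °C to rt
Reagents that add atoms: none
Why: Fluoride-mediated desilylation frees the benzylic alcohol without touching the acetonide or the benzyl-type ethers.

Step 19
Reactants: 25 ArD-methanol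
Product: 26 ArD-methyl bromide, (4R,5S)-5-[5-(bromomethyl)-3-methoxy-2-(BMB-oxy)phenyl]-4-(4-benzyloxy-3-methoxyphenyl)-2,2-dimethyl-1,3-dioxane
Conditions: CBr4, PPh3, CH2Cl2, 0 °C; used at once
Reagents that add atoms: carbon tetrabromide, BrC(Br)(Br)Br
Why: Appel bromination gives the benzylic bromide under neutral conditions that the acetonide survives.

Step 20
Reactants: 27 4-tert-butoxy-4-oxobutanoic acid (mono-tert-butyl succinate); 18 (R)-4-benzyl-1,3-oxazolidin-2-one
Product: 29 tert-butyl 4-[(R)-4-benzyl-2-oxo-1,3-oxazolidin-3-yl]-4-oxobutanoate, via mixed pivalic anhydride 28 (not isolated)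
Conditions: PivCl, Et3N, THF, −20 °C; then 18, LiCl, rt
Reagents that add atoms: none
Why: N-Acylation of the oxazolidinone by a mixed anhydride, as in step 14, gives the chiral succinate equivalent.

Step 21
Reactants: 29 tert-butyl 4-[(R)-4-benzyl-2-oxo-1,3-oxazolidin-3-yl]-4-oxobutanoate (1.5 equiv); 26 ArD-methyl bromide
Product: 30 tert-butyl (3R)-4-[(R)-4-benzyl-2-oxo-1,3-oxazolidin-3-yl]-4-oxo-3-(ArD-methyl)butanoate
Conditions: NaN(SiMe3)2, THF, −78 °C; then 26, −78 to −40 °C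
Reagents that add atoms: none
Why: Evans alkylation, in which the amide base removes the more acidic imide α-proton to give a chelated Z-enolate that is benzylated on the face opposite the auxiliary benzyl group, setting the future lactone Cβ as R.

Step 22
Reactants: 30 tert-butyl (3R)-4-[(R)-4-benzyl-2-oxo-1,3-oxazolidin-3-yl]-4-oxo-3-(ArD-methyl)butanoate
Product: 32 (4R)-4-(ArD-methyl)oxolan-2-one, via hydroxy tert-butyl ester 31 (not isolated)
Conditions: LiBH4, MeOH (1 equiv), THF, 0 °C; aqueous work-up; KOt-Bu (0.1 equiv), THF, 0 °C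
Reagents that add atoms: none
Why: Chemoselective borohydride reduction of the imide beside the tert-butyl ester, followed by alkoxide-catalysed 5-exo-trig lactonisation with loss of tert-butanol, gives the (R)-β-benzyl-γ-butyrolactone without acid that would open the acetonide.

Step 23
Reactants: 32 (4R)-4-(ArD-methyl)oxolan-2-one; 17 (2S,3R)-5-(bromomethyl)-2-(4-benzyloxy-3-methoxyphenyl)-7-methoxy-3-(TrO-methyl)-2,3-dihydrobenzofuran
Product: 33 (3R,4R)-4-(ArD-methyl)-3-{[(2S,3R)-2-(4-benzyloxy-3-methoxyphenyl)-7-methoxy-3-(TrO-methyl)-2,3-dihydrobenzofuran-5-yl]methyl}oxolan-2-one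
Conditions: LiN(SiMe3)2, THF, −78 °C; then 17, DMPU, −78 to −40 °C
Reagents that add atoms: none
Why: Lactone enolate alkylation, in which the lithium enolate is benzylated anti to the β-benzyl group and should give the trans (3R,4R) lactone, the usual outcome for β-substituted butyrolactone enolates.

Step 24
Reactants: 33 (3R,4R)-4-(ArD-methyl)-3-{[(2S,3R)-2-(4-benzyloxy-3-methoxyphenyl)-7-methoxy-3-(TrO-methyl)-2,3-dihydrobenzofuran-5-yl]methyl}oxolan-2-one
Product: 34 (3R,4R)-3-{[(2S,3R)-2-(4-benzyloxy-3-methoxyphenyl)-3-(hydroxymethyl)-7-methoxy-2,3-dihydrobenzofuran-5-yl]methyl}-4-{3-[(1R,2S)-1-(4-benzyloxy-3-methoxyphenyl)-1,3-dihydroxypropan-2-yl]-5-methoxy-4-(BMB-oxy)benzyl}oxolan-2-one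
Conditions: AcOH/H2O/THF (4:1:1), 45 °C
Reagents that add atoms: none
Why: Acid-catalysed hydrolysis cleaves the isopropylidene acetal and the trityl ether together, the weak acid sparing the lactone, the dihydrobenzofuran and the benzyl-type aryl ethers, and any ionisation at C7' is harmless because that centre is oxidised next.

Step 25
Reactants: 34 the triol of step 24
Product: 35 (3R,4R)-3-{[(2S,3R)-2-(4-benzyloxy-3-methoxyphenyl)-3-(hydroxymethyl)-7-methoxy-2,3-dihydrobenzofuran-5-yl]methyl}-4-{3-[(2S)-1-(4-benzyloxy-3-methoxyphenyl)-3-hydroxy-1-oxopropan-2-yl]-5-methoxy-4-(BMB-oxy)benzyl}oxolan-2-one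
Conditions: MnO2 (activated, excess), CH2Cl2, rt
Reagents that add atoms: none
Why: Chemoselective MnO2 oxidation of the only benzylic alcohol to the aryl ketone, the two primary alcohols being non-benzylic and the neutral heterogeneous medium protecting the enolisable C8' centre.

Step 26
Reactants: 35 the ketone of step 25
Product: 36 CNP0111438.1, (3R,4R)-3-{[(2S,3R)-2-(4-hydroxy-3-methoxyphenyl)-3-(hydroxymethyl)-7-methoxy-2,3-dihydrobenzofuran-5-yl]methyl}-4-{4-hydroxy-3-[(2S)-3-hydroxy-1-(4-hydroxy-3-methoxyphenyl)-1-oxopropan-2-yl]-5-methoxybenzyl}oxolan-2-one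
Conditions: H2 (1 atm), 10% Pd/C, EtOAc/THF, rt; stopped at the calculated uptake
Reagents that add atoms: none
Why: Catalytic hydrogenolysis of the three benzyl-type aryl ethers (two benzyl, one BMB) under neutral conditions should be fast compared with reduction of the electron-rich aryl ketone or cleavage of the cyclic benzylic ether, and avoids the base or acid that would epimerise C8' or dehydrate the hydroxy ketone.

Compound list
1 | 5-bromovanillin | COc1cc(C=O)cc(Br)c1O | starting material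
2 | 4-(benzyloxy)-3-methoxybenzyl alcohol | COc1cc(CO)ccc1OCc1ccccc1 | starting material
3 | 3-bromo-5-methoxy-4-(BMB-oxy)benzaldehyde | COc1cc(C=O)cc(Br)c1OCc1ccc(OCc2ccccc2)c(OC)c1 | intermediate
4 | [3-bromo-5-methoxy-4-(BMB-oxy)phenyl]methanol | COc1cc(CO)cc(Br)c1OCc1ccc(OCc2ccccc2)c(OC)c1 | intermediate
5 | [3-bromo-5-methoxy-4-(BMB-oxy)benzyl]oxy-triisopropylsilane | COc1cc(CO[Si](C(C)C)(C(C)C)C(C)C)cc(Br)c1OCc1ccc(OCc2ccccc2)c(OC)c1 | intermediate
6 | dimethyl malonate | COC(=O)CC(=O)OC | starting material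
7 | dimethyl 2-[3-methoxy-2-(BMB-oxy)-5-(TIPSO-methyl)phenyl]malonate | COC(=O)C(C(=O)OC)c1cc(CO[Si](C(C)C)(C(C)C)C(C)C)cc(OC)c1OCc1ccc(OCc2ccccc2)c(OC)c1 | intermediate
8 | 2-[3-methoxy-2-(BMB-oxy)-5-(TIPSO-methyl)phenyl]malonic acid | OC(=O)C(C(=O)O)c1cc(CO[Si](C(C)C)(C(C)C)C(C)C)cc(OC)c1OCc1ccc(OCc2ccccc2)c(OC)c1 | intermediate
9 | 2-[3-methoxy-2-(BMB-oxy)-5-(TIPSO-methyl)phenyl]acetic acid | OC(=O)Cc1cc(CO[Si](C(C)C)(C(C)C)C(C)C)cc(OC)c1OCc1ccc(OCc2ccccc2)c(OC)c1 | intermediate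
10 | methyl 2-[3-methoxy-2-(BMB-oxy)-5-(TIPSO-methyl)phenyl]acetate | COC(=O)Cc1cc(CO[Si](C(C)C)(C(C)C)C(C)C)cc(OC)c1OCc1ccc(OCc2ccccc2)c(OC)c1 | intermediate
11 | methyl 2-diazo-2-[3-methoxy-2-(BMB-oxy)-5-(TIPSO-methyl)phenyl]acetate | COC(=O)C(=[N+]=[N-])c1cc(CO[Si](C(C)C)(C(C)C)C(C)C)cc(OC)c1OCc1ccc(OCc2ccccc2)c(OC)c1 | intermediate
12 | methyl (2S,3R)-2-(4-benzyloxy-3-methoxyphenyl)-7-methoxy-5-(TIPSO-methyl)-2,3-dihydrobenzofuran-3-carboxylate (cis) | COC(=O)[C@@H]1c2cc(CO[Si](C(C)C)(C(C)C)C(C)C)cc(OC)c2O[C@@H]1c1ccc(OCc2ccccc2)c(OC)c1 | intermediate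
13 | methyl (2S,3S)-2-(4-benzyloxy-3-methoxyphenyl)-7-methoxy-5-(TIPSO-methyl)-2,3-dihydrobenzofuran-3-carboxylate (trans) | COC(=O)[C@H]1c2cc(CO[Si](C(C)C)(C(C)C)C(C)C)cc(OC)c2O[C@@H]1c1ccc(OCc2ccccc2)c(OC)c1 | intermediate
14 | [(2S,3R)-2-(4-benzyloxy-3-methoxyphenyl)-7-methoxy-5-(TIPSO-methyl)-2,3-dihydrobenzofuran-3-yl]methanol (trans) | OC[C@H]1c2cc(CO[Si](C(C)C)(C(C)C)C(C)C)cc(OC)c2O[C@@H]1c1ccc(OCc2ccccc2)c(OC)c1 | intermediate
15 | (2S,3R)-2-(4-benzyloxy-3-methoxyphenyl)-7-methoxy-5-(TIPSO-methyl)-3-(TrO-methyl)-2,3-dihydrobenzofuran | C(c1ccccc1)(c1ccccc1)(c1ccccc1)OC[C@H]1c2cc(CO[Si](C(C)C)(C(C)C)C(C)C)cc(OC)c2O[C@@H]1c1ccc(OCc2ccccc2)c(OC)c1 | intermediate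
16 | [(2S,3R)-2-(4-benzyloxy-3-methoxyphenyl)-7-methoxy-3-(TrO-methyl)-2,3-dihydrobenzofuran-5-yl]methanol | C(c1ccccc1)(c1ccccc1)(c1ccccc1)OC[C@H]1c2cc(CO)cc(OC)c2O[C@@H]1c1ccc(OCc2ccccc2)c(OC)c1 | intermediate
17 | (2S,3R)-5-(bromomethyl)-2-(4-benzyloxy-3-methoxyphenyl)-7-methoxy-3-(TrO-methyl)-2,3-dihydrobenzofuran | C(c1ccccc1)(c1ccccc1)(c1ccccc1)OC[C@H]1c2cc(CBr)cc(OC)c2O[C@@H]1c1ccc(OCc2ccccc2)c(OC)c1 | intermediate
18 | (R)-4-benzyl-1,3-oxazolidin-2-one | O=C1N[C@H](Cc2ccccc2)CO1 | starting material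
19 | pivalic 2-[3-methoxy-2-(BMB-oxy)-5-(TIPSO-methyl)phenyl]acetic anhydride | CC(C)(C)C(=O)OC(=O)Cc1cc(CO[Si](C(C)C)(C(C)C)C(C)C)cc(OC)c1OCc1ccc(OCc2ccccc2)c(OC)c1 | intermediate
20 | (R)-4-benzyl-3-{2-[3-methoxy-2-(BMB-oxy)-5-(TIPSO-methyl)phenyl]acetyl}-1,3-oxazolidin-2-one | O=C1OC[C@@H](Cc2ccccc2)N1C(=O)Cc1cc(CO[Si](C(C)C)(C(C)C)C(C)C)cc(OC)c1OCc1ccc(OCc2ccccc2)c(OC)c1 | intermediate
21 | 4-(benzyloxy)-3-methoxybenzaldehyde | COc1cc(C=O)ccc1OCc1ccccc1 | starting material
22 | (R)-4-benzyl-3-{(2R,3R)-3-(4-benzyloxy-3-methoxyphenyl)-3-hydroxy-2-[3-methoxy-2-(BMB-oxy)-5-(TIPSO-methyl)phenyl]propanoyl}-1,3-oxazolidin-2-one | O=C1OC[C@@H](Cc2ccccc2)N1C(=O)[C@H](c1cc(CO[Si](C(C)C)(C(C)C)C(C)C)cc(OC)c1OCc1ccc(OCc2ccccc2)c(OC)c1)[C@@H](O)c1ccc(OCc2ccccc2)c(OC)c1 | intermediate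
23 | (1R,2S)-1-(4-benzyloxy-3-methoxyphenyl)-2-[3-methoxy-2-(BMB-oxy)-5-(TIPSO-methyl)phenyl]propane-1,3-diol | OC[C@H](c1cc(CO[Si](C(C)C)(C(C)C)C(C)C)cc(OC)c1OCc1ccc(OCc2ccccc2)c(OC)c1)[C@@H](O)c1ccc(OCc2ccccc2)c(OC)c1 | intermediate
24 | (4R,5S)-4-(4-benzyloxy-3-methoxyphenyl)-5-[3-methoxy-2-(BMB-oxy)-5-(TIPSO-methyl)phenyl]-2,2-dimethyl-1,3-dioxane | CC1(C)OC[C@H](c2cc(CO[Si](C(C)C)(C(C)C)C(C)C)cc(OC)c2OCc2ccc(OCc3ccccc3)c(OC)c2)[C@@H](O1)c1ccc(OCc2ccccc2)c(OC)c1 | intermediate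
25 | ArD-methanol | CC1(C)OC[C@H](c2cc(CO)cc(OC)c2OCc2ccc(OCc3ccccc3)c(OC)c2)[C@@H](O1)c1ccc(OCc2ccccc2)c(OC)c1 | intermediate
26 | ArD-methyl bromide | CC1(C)OC[C@H](c2cc(CBr)cc(OC)c2OCc2ccc(OCc3ccccc3)c(OC)c2)[C@@H](O1)c1ccc(OCc2ccccc2)c(OC)c1 | intermediate
27 | 4-tert-butoxy-4-oxobutanoic acid | CC(C)(C)OC(=O)CCC(=O)O | starting material
28 | pivalic 4-tert-butoxy-4-oxobutanoic anhydride | CC(C)(C)OC(=O)CCC(=O)OC(=O)C(C)(C)C | intermediate
29 | tert-butyl 4-[(R)-4-benzyl-2-oxo-1,3-oxazolidin-3-yl]-4-oxobutanoate | O=C1OC[C@@H](Cc2ccccc2)N1C(=O)CCC(=O)OC(C)(C)C | intermediate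
30 | tert-butyl (3R)-4-[(R)-4-benzyl-2-oxo-1,3-oxazolidin-3-yl]-4-oxo-3-(ArD-methyl)butanoate | O=C1OC[C@@H](Cc2ccccc2)N1C(=O)[C@@H](CC(=O)OC(C)(C)C)Cc1cc([C@H]2COC(C)(C)O[C@H]2c2ccc(OCc3ccccc3)c(OC)c2)c(OCc2ccc(OCc3ccccc3)c(OC)c2)c(OC)c1 | intermediate
31 | tert-butyl (3R)-4-hydroxy-3-(ArD-methyl)butanoate | OC[C@@H](CC(=O)OC(C)(C)C)Cc1cc([C@H]2COC(C)(C)O[C@H]2c2ccc(OCc3ccccc3)c(OC)c2)c(OCc2ccc(OCc3ccccc3)c(OC)c2)c(OC)c1 | intermediate
32 | (4R)-4-(ArD-methyl)oxolan-2-one | O=C1C[C@@H](Cc2cc([C@H]3COC(C)(C)O[C@H]3c3ccc(OCc4ccccc4)c(OC)c3)c(OCc3ccc(OCc4ccccc4)c(OC)c3)c(OC)c2)CO1 | intermediate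
33 | (3R,4R)-4-(ArD-methyl)-3-{[(2S,3R)-2-(4-benzyloxy-3-methoxyphenyl)-7-methoxy-3-(TrO-methyl)-2,3-dihydrobenzofuran-5-yl]methyl}oxolan-2-one | O=C1[C@H](Cc2cc(OC)c3O[C@H](c4ccc(OCc5ccccc5)c(OC)c4)[C@@H](COC(c4ccccc4)(c4ccccc4)c4ccccc4)c3c2)[C@@H](Cc2cc([C@H]3COC(C)(C)O[C@H]3c3ccc(OCc4ccccc4)c(OC)c3)c(OCc3ccc(OCc4ccccc4)c(OC)c3)c(OC)c2)CO1 | intermediate
34 | triol: (3R,4R)-lactone with the (2S,3R)-3-(hydroxymethyl)dihydrobenzofuran arm and the (1R,2S)-1,3-dihydroxy arm, three benzyl-type ethers | O=C1[C@H](Cc2cc(OC)c3O[C@H](c4ccc(OCc5ccccc5)c(OC)c4)[C@@H](CO)c3c2)[C@@H](Cc2cc([C@@H](CO)[C@@H](O)c3ccc(OCc4ccccc4)c(OC)c3)c(OCc3ccc(OCc4ccccc4)c(OC)c3)c(OC)c2)CO1 | intermediate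
35 | (2S)-ketone of 34, three benzyl-type ethers | O=C1[C@H](Cc2cc(OC)c3O[C@H](c4ccc(OCc5ccccc5)c(OC)c4)[C@@H](CO)c3c2)[C@@H](Cc2cc([C@@H](CO)C(=O)c3ccc(OCc4ccccc4)c(OC)c3)c(OCc3ccc(OCc4ccccc4)c(OC)c3)c(OC)c2)CO1 | intermediate
36 | CNP0111438.1 | O=C1[C@H](Cc2cc(OC)c3O[C@H](c4ccc(O)c(OC)c4)[C@@H](CO)c3c2)[C@@H](Cc2cc([C@@H](CO)C(=O)c3ccc(O)c(OC)c3)c(O)c(OC)c2)CO1 | target

Total step count: 26 steps.
Longest linear sequence: 17 steps (1–5, 14–19, 21–26; the line through 6–13 and 23–26 is equally long).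

Steps most likely to fail

Step 8. The catalyst may discriminate the two enantiotopic benzylic hydrogens poorly on this doubly ortho-substituted aryl ether, or the carbenoid may be diverted into cycloaddition with the electron-rich benzyl ring or into dimerisation. Fallback, setting out from 9 and coming back at 14: the dihydrofuran ring is closed through its C2–O1 bond instead. Acid 9 is attached to (S)-4-benzyl-1,3-oxazolidin-2-one as in step 14 to give the (S)-imide F1. Its boron enolate adds to 21 as in step 15 to give the enantiomeric syn-aldol adduct F2, and LiBH4 gives the diol F3. Trifluoroacetic acid with pentamethylbenzene in CH2Cl2 at 0 °C removes the BMB group to give the phenol F4. In the same medium its benzylic carbinol ionises and is trapped by the phenol oxygen, closing the thermodynamically preferred trans ring with C3 fixed by the aldol; the product is alcohol 14.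

Step 25. Oxidation of the hindered benzylic carbinol on the oxide surface may be slow, and the β-hydroxy ketone may suffer retro-aldol loss of formaldehyde, dehydration or epimerisation at C8' on prolonged contact. Fallback, setting out from 34 and coming back at 35: TBSCl/imidazole at 0 °C silylates only the two primary hydroxyls to give the bis-silyl ether F5. The remaining secondary carbinol is oxidised quickly with NaHCO3-buffered Dess–Martin periodinane to the ketone F6. HF·pyridine in THF then removes both silyl groups under mildly acidic conditions to give 35.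

Step 21. The electron-rich benzylic bromide may ionise and decompose before C-alkylation, and benzylation of the chelated succinate enolate may be slow enough for enolate equilibration to erode regio- and facial control. Fallback, setting out from 25 and coming back at 32: the lactone stereocentre is set by hydrogenation instead of alkylation. MnO2 oxidises 25 to the aldehyde F7. Stobbe condensation with dimethyl succinate (KOt-Bu, t-BuOH) gives the E half-ester F8. Hydrogenation with a cationic rhodium bisphosphine catalyst such as [Rh(cod)(Me-DuPhos)]BF4, ligand antipode chosen for the R acid, gives the half-ester F9. Reduction of its potassium salt with Ca(BH4)2 and acidification to pH 3 closes lactone 32.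

Further compounds
F1 | step 8 | (S)-4-benzyl-3-{2-[3-methoxy-2-(BMB-oxy)-5-(TIPSO-methyl)phenyl]acetyl}-1,3-oxazolidin-2-one | O=C1OC[C@H](Cc2ccccc2)N1C(=O)Cc1cc(CO[Si](C(C)C)(C(C)C)C(C)C)cc(OC)c1OCc1ccc(OCc2ccccc2)c(OC)c1
F2 | step 8 | (S)-4-benzyl-3-{(2S,3S)-3-(4-benzyloxy-3-methoxyphenyl)-3-hydroxy-2-[3-methoxy-2-(BMB-oxy)-5-(TIPSO-methyl)phenyl]propanoyl}-1,3-oxazolidin-2-one | O=C1OC[C@H](Cc2ccccc2)N1C(=O)[C@@H](c1cc(CO[Si](C(C)C)(C(C)C)C(C)C)cc(OC)c1OCc1ccc(OCc2ccccc2)c(OC)c1)[C@H](O)c1ccc(OCc2ccccc2)c(OC)c1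
F3 | step 8 | (1S,2R)-1-(4-benzyloxy-3-methoxyphenyl)-2-[3-methoxy-2-(BMB-oxy)-5-(TIPSO-methyl)phenyl]propane-1,3-diol | OC[C@@H](c1cc(CO[Si](C(C)C)(C(C)C)C(C)C)cc(OC)c1OCc1ccc(OCc2ccccc2)c(OC)c1)[C@H](O)c1ccc(OCc2ccccc2)c(OC)c1
F4 | step 8 | (1S,2R)-1-(4-benzyloxy-3-methoxyphenyl)-2-[2-hydroxy-3-methoxy-5-(TIPSO-methyl)phenyl]propane-1,3-diol | OC[C@@H](c1cc(CO[Si](C(C)C)(C(C)C)C(C)C)cc(OC)c1O)[C@H](O)c1ccc(OCc2ccccc2)c(OC)c1
F5 | step 25 | bis(tert-butyldimethylsilyl) ether of 34 at the two primary hydroxyls | O=C1[C@H](Cc2cc(OC)c3O[C@H](c4ccc(OCc5ccccc5)c(OC)c4)[C@@H](CO[Si](C)(C)C(C)(C)C)c3c2)[C@@H](Cc2cc([C@@H](CO[Si](C)(C)C(C)(C)C)[C@@H](O)c3ccc(OCc4ccccc4)c(OC)c3)c(OCc3ccc(OCc4ccccc4)c(OC)c3)c(OC)c2)CO1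
F6 | step 25 | bis(tert-butyldimethylsilyl) ether of 35 | O=C1[C@H](Cc2cc(OC)c3O[C@H](c4ccc(OCc5ccccc5)c(OC)c4)[C@@H](CO[Si](C)(C)C(C)(C)C)c3c2)[C@@H](Cc2cc([C@@H](CO[Si](C)(C)C(C)(C)C)C(=O)c3ccc(OCc4ccccc4)c(OC)c3)c(OCc3ccc(OCc4ccccc4)c(OC)c3)c(OC)c2)CO1
F7 | step 21 | ArD-carbaldehyde, 3-[(4R,5S)-4-(4-benzyloxy-3-methoxyphenyl)-2,2-dimethyl-1,3-dioxan-5-yl]-5-methoxy-4-(BMB-oxy)benzaldehyde | CC1(C)OC[C@H](c2cc(C=O)cc(OC)c2OCc2ccc(OCc3ccccc3)c(OC)c2)[C@@H](O1)c1ccc(OCc2ccccc2)c(OC)c1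
F8 | step 21 | (E)-4-ArD-3-(methoxycarbonyl)but-3-enoic acid | COC(=O)/C(CC(=O)O)=C/c1cc([C@H]2COC(C)(C)O[C@H]2c2ccc(OCc3ccccc3)c(OC)c2)c(OCc2ccc(OCc3ccccc3)c(OC)c2)c(OC)c1
F9 | step 21 | (3R)-4-ArD-3-(methoxycarbonyl)butanoic acid | COC(=O)[C@@H](CC(=O)O)Cc1cc([C@H]2COC(C)(C)O[C@H]2c2ccc(OCc3ccccc3)c(OC)c2)c(OCc2ccc(OCc3ccccc3)c(OC)c2)c(OC)c1
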